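Readings and results are simulated for an exercise; noise was put on by code.

No constant is given for these flasks, so I have to read one from the runs.

| setting | Wednesday's | Monday's | zeta | eta |
|---|---|---|---|---|
| starting material | 0.32 M | 0.32 M | 0.32 M | 0.32 M |
| second substrate | 0.19 M | 0.91 M | 0.150 M | 0.640 M |
| free catalyst | 3.2 mM | 3.2 mM | 3.2 mM | 3.2 mM |
| remark | run made earlier | run made earlier |  |  |
| time |  |  | 0.25 h | 1.0 h |

| run | time / min | target / % |
|---|---|---|
| Wednesday's | 2.50 | 2 |
| Wednesday's | 8.00 | 8 |
| Wednesday's | 15.0 | 12 |
| Wednesday's | 20.0 | 16 |
| Wednesday's | 30.0 | 24 |
| Monday's | 2.50 | 0 |
| Monday's | 8.00 | 8 |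
| Monday's | 15.0 | 9 |
| Monday's | 20.0 | 12 |
| Monday's | 30.0 | 17 |

(scatter of a reading: 2 percentage points)

1. which of the two ends with the higher amount of target, in percent of the starting material charged ("neither" if they lie within 2 percentage points) (zeta / eta / neither)
2. target at the end, in percent of the starting material charged, zeta
3. target at the end, in percent of the starting material charged, eta

My first try is a straight line through the last reading. The objection comes at once: starting material falls as target forms, so a line through a reading already holds some of that fall. So I divide the last reading by its time and by the mean fraction left, which I take as one minus half the target. Wednesday's run gives 0.545 h⁻¹. This is the pace: the fraction of the starting material still present that turns into target per unit time, a pseudo-first-order constant for one charge of second substrate. Monday's run gives a lower pace, 0.372 h⁻¹.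

Target is then pace times time times mean fraction left, and that fraction depends on the answer, so I go round. Zeta's second substrate lies nearer Wednesday's, so I take Wednesday's pace. Pace times time gives 13.6%, and putting this back gives 12.7%. A second round gives 12.8%, so my figure for zeta stands.

Eta's second substrate lies nearer Monday's, so I take Monday's pace. The first figure is 37.2%, and the correction now bites: 30.3%. But that round took off too much, and the next gives 31.5%. I commit to that, so by my reckoning eta ends higher than zeta.

Two doubts remain. Wednesday's 24% carries a scatter of 2 percentage points. And my fraction left counts target as the one way out for starting material, while eta runs twice as long as any reading. I cannot compute that away, so my eta figure may stand too high.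

The forecast says eta, with 12% for zeta and 35% for eta, holding that “the dependence on starting material appears weak”. On eta it stands above my figure.

The flasks give 13.0% for zeta and 26.8% for eta, so eta ends higher.

    starting material + free catalyst ⇌ catalyst intermediate A (K = 1.10 L mol⁻¹, k = 3.70 L mol⁻¹ s⁻¹)
    catalyst intermediate B → free catalyst + second product (k = 0.0680 s⁻¹)
    starting material + target → side product (k = 0.00100 L mol⁻¹ s⁻¹)
    second substrate + free catalyst ⇌ catalyst intermediate B (K = 1.70 L mol⁻¹, k = 0.130 L mol⁻¹ s⁻¹)
    catalyst intermediate A → free catalyst + target (k = 0.0750 s⁻¹)

At 1.00 h eta holds 48% of its starting material, with 26.8% as target and 24.7% as side product, so less is left than one minus target. With the mean of start and end, 74.2%, Monday's pace gives 27.6%. The neighbour is zeta read at 1.0 h, with Wednesday's pace. It has 40% of its starting material left and 27.7% as side product, so the mean is 69.8%. The reckoning gives 38.0%, and that flask holds 32.7% target.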